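## Retrosynthetic overview

1. The target comes from regioselective C11 acetylation of a triol. The triol comes from desilylation of the 1,7-bis(isovalerate).
2. The C7 ester comes from Luche reduction of a cyclopentenone, which sits in a stabilised push–pull dienone. The C1 acylal comes from acylation of a lactol. The lactol arises by spontaneous cyclisation of a 1,5-dialdehyde, generated by ozonolysis of a C9 vinyl group. The pyran ring is therefore formed last.
3. The C4(C11)–C3 unit comes from a Mukaiyama–Michael addition of the silyl enol ether of 3-silyloxypropanal to a cyclopentenone. Saegusa oxidation then restores the C5=C6 alkene.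
4. The C8 quaternary carbinol and C10 come from α-hydroxylation (Rubottom), then α′-hydroxymethylation anti to the C9 vinyl group. C9 comes from trans-cuprate addition to (R)-4-OTBS-cyclopentenone with elimination, which transfers chirality.

Assumption: the target's 1-OIsov is cis to H-9 (natural valepotriate configuration), and the cyclopentane numbering follows the iridoid numbering in the SMILES. In the descriptors below, β means the same face as H-9.

---

## Route

**Step 1**
Reactants: 1 (R)-4-(tert-butyldimethylsilyloxy)cyclopent-2-en-1-one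
Product: 2, the TES enol ether (C7=C8) of trans-5β-OTBS-9α-vinylcyclopentanone
Conditions: CH2=CHMgBr, CuBr·SMe2, then TESCl, HMPA, THF, −78 °C
Reagents that add atoms: vinylmagnesium bromide (C=C[Mg]Br); chlorotriethylsilane (CC[Si](Cl)(CC)CC)
Why: Cuprate conjugate addition occurs trans to the 4-OTBS group and sets C9, which carries the future C1. The enolate is trapped regiospecifically as the silyl enol ether.

**Step 2**
Reactants: 2
Product: 3, 8-(TESO)-9α-vinyl-5β-OTBS-cyclopentan-7-one
Conditions: mCPBA, NaHCO3, CH2Cl2, 0 °C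
Reagents that add atoms: mCPBA (OOC(=O)c1cccc(Cl)c1)
Why: Rubottom oxidation epoxidises the silyl enol ether and the silyl group migrates, giving the α-silyloxy ketone. C8 is oxygenated trans to the vinyl group, and its configuration is erased in step 4.

**Step 3**
Reactants: 3
Product: 4, 8β-(TESO)-9α-vinylcyclopent-5-en-7-one
Conditions: DBU, CH2Cl2, 25 °C
Reagents that add atoms: none
Why: E1cB elimination of TBSOH from the β-silyloxy ketone (C6 enolate) forms the C5=C6 enone and removes the temporary C5 stereocentre. C9 is untouched.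

**Step 4**
Reactants: 4
Product: 5, 8α-(TESO)-8β-(hydroxymethyl)-9α-vinylcyclopent-5-en-7-one
Conditions: LDA, THF, −78 °C; then monomeric HCHO, −78 °C
Reagents that add atoms: formaldehyde (C=O)
Why: Kinetic deprotonation occurs only at C8 because C6 is sp2 (α′-enolate). The aldol with HCHO occurs anti to the C9 vinyl group, so C10 is β and the oxygen ends up α, cis to C1, as in the target.

**Step 5**
Reactants: 5
Product: 6, the C10-OTBS ether of 5
Conditions: TBSCl, imidazole, DMAP (cat.), DMF, 25 °C
Reagents that add atoms: TBSCl (CC(C)(C)[Si](C)(C)Cl)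
Why: Silylation of the primary alcohol prevents later acylation at C10.

**Step 6**
Reactants: 7 3-(tert-butyldimethylsilyloxy)propanal
Product: 8, TMSO–CH=CH–CH2OTBS (Z/E mixture)
Conditions: TMSCl, Et3N, NaI, MeCN, 25 °C
Reagents that add atoms: chlorotrimethylsilane (C[Si](C)(C)Cl)
Why: Silyl enol ether formation makes the aldehyde a nucleophilic C4(C11)–C3 synthon. The TBS ether avoids the β-acetoxy aldehyde elimination that a C11 acetate would risk.

**Step 7**
Reactants: 6 and 8
Product: 9, the Mukaiyama–Michael adduct (C5–C4H(CH2OTBS)–CHO; TMS enol ether C6=C7). C4 and C5 are undefined.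
Conditions: TMSOTf (5 mol %), CH2Cl2, −78 °C
Reagents that add atoms: none
Why: Mukaiyama–Michael 1,4-addition occurs anti to the C9 vinyl group. The new C4 and C5 stereocentres are temporary because both become sp2 later.

**Step 8**
Reactants: 9
Product: 10, the enone-aldehyde (C5=C6–C7=O; C4 undefined)
Conditions: Pd(OAc)2 (10 mol %), benzoquinone, MeCN, 25 °C
Reagents that add atoms: none
Why: Saegusa–Ito oxidation of the silyl enol ether restores C5=C6, now β-substituted. C8 is quaternary, so only one regiochemistry is possible.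

**Step 9**
Reactants: 10
Product: 11, the lactol-dienone (pyran ring formed, C3=C4 enol ether, C1-OH anomeric mixture)
Conditions: O3, CH2Cl2, −78 °C; then PPh3; then PPTS (cat.), 25 °C
Reagents that add atoms: ozone ([O-][O+]=O), which supplies the C1 aldehyde oxygen
Why: Ozonolysis converts the terminal vinyl alkene selectively (the enone is electron-poor) into the C1 aldehyde. The 1,5-dialdehyde enolises at the very acidic C4 and closes by oxa-cyclisation to the push–pull lactol.

**Step 10**
Reactants: 11
Product: 12, the 1β-isovalerate (acylal) of 11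
Conditions: iPrCH2COCl, pyridine, DMAP (cat.), CH2Cl2, 0 °C
Reagents that add atoms: isovaleryl chloride (CC(C)CC(=O)Cl)
Why: Acylation of the anomerising lactol under basic conditions favours the 1β-acylal, which is the natural configuration cis to H-9 and trans to C8. C1 is set here.

**Step 11**
Reactants: 12
Product: 13, the 7β-allylic alcohol
Conditions: NaBH4, CeCl3·7H2O, MeOH/CH2Cl2, −78 °C
Reagents that add atoms: none
Why: Luche 1,2-reduction. Hydride attacks from the α face, anti to the larger C10 CH2OTBS group, giving 7β-OH trans to the 8α-oxygen. C7 is set here.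

**Step 12**
Reactants: 13 (crude, used immediately)
Product: 14, the 1,7-bis(isovalerate)
Conditions: iPrCH2COCl, pyridine, DMAP (cat.), CH2Cl2, 0 °C
Reagents that add atoms: isovaleryl chloride (CC(C)CC(=O)Cl)
Why: Immediate acylation traps the ionisation-prone allylic alcohol. The tertiary C8–OTES and primary silyl ethers are unaffected.

**Step 13**
Reactants: 14
Product: 15, the triol (C8, C10, C11 free)
Conditions: HF·pyridine, pyridine/THF, 0 → 20 °C
Reagents that add atoms: none
Why: Buffered HF removes TES and the primary TBS ethers under non-basic, non-aqueous conditions that the acylal and diene tolerate.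

**Step 14**
Reactants: 15
Product: 16, the target
Conditions: Novozym 435, vinyl acetate, MTBE, 20 °C
Reagents that add atoms: vinyl acetate (CC(=O)OC=C)
Why: The lipase acetylates the unhindered allylic C11 primary alcohol in preference to the neopentyl C10 alcohol and the tertiary C8 alcohol, under neutral conditions.

---

## Compound list

1 | (R)-4-(TBSO)cyclopent-2-en-1-one | CC(C)(C)[Si](C)(C)O[C@@H]1CC(=O)C=C1 | starting material
2 | TES enol ether of 5β-OTBS-9α-vinylcyclopentanone | CC[Si](CC)(CC)OC1=C[C@@H](C=C)[C@H](O[Si](C)(C)C(C)(C)C)C1 | intermediate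
3 | 8-(TESO)-9α-vinyl-5β-OTBS-cyclopentan-7-one | O=C1C[C@@H](O[Si](C)(C)C(C)(C)C)[C@H](C=C)[C@H]1O[Si](CC)(CC)CC | intermediate
4 | 8β-(TESO)-9α-vinylcyclopent-5-en-7-one | O=C1C=C[C@H](C=C)[C@H]1O[Si](CC)(CC)CC | intermediate
5 | 8α-(TESO)-8β-(hydroxymethyl)-9α-vinylcyclopent-5-en-7-one | O=C1C=C[C@H](C=C)[C@]1(CO)O[Si](CC)(CC)CC | intermediate
6 | C10-OTBS ether of 5 | O=C1C=C[C@H](C=C)[C@]1(CO[Si](C)(C)C(C)(C)C)O[Si](CC)(CC)CC | intermediate
7 | 3-(TBSO)propanal | CC(C)(C)[Si](C)(C)OCCC=O | starting material
8 | 1-TMSO-3-TBSO-prop-1-ene (Z/E) | C[Si](C)(C)OC=CCO[Si](C)(C)C(C)(C)C | intermediate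
9 | Mukaiyama–Michael adduct, TMS enol ether (C4, C5 undefined) | C[Si](C)(C)OC1=CC(C(C=O)CO[Si](C)(C)C(C)(C)C)[C@H](C=C)[C@]1(CO[Si](C)(C)C(C)(C)C)O[Si](CC)(CC)CC | intermediate
10 | enone-aldehyde (C4 undefined) | O=CC(CO[Si](C)(C)C(C)(C)C)C1=CC(=O)[C@@](CO[Si](C)(C)C(C)(C)C)(O[Si](CC)(CC)CC)[C@H]1C=C | intermediate
11 | lactol-dienone (C1 anomeric mixture) | OC1OC=C(CO[Si](C)(C)C(C)(C)C)C2=CC(=O)[C@@](CO[Si](C)(C)C(C)(C)C)(O[Si](CC)(CC)CC)[C@@H]12 | intermediate
12 | 1β-isovalerate, 7-ketone | CC(C)(C)[Si](C)(C)OCC1=CO[C@@H](OC(=O)CC(C)C)[C@H]2C1=CC(=O)[C@]2(O[Si](CC)(CC)CC)CO[Si](C)(C)C(C)(C)C | intermediate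
13 | 7β-alcohol | CC(C)(C)[Si](C)(C)OCC1=CO[C@@H](OC(=O)CC(C)C)[C@H]2C1=C[C@H](O)[C@]2(O[Si](CC)(CC)CC)CO[Si](C)(C)C(C)(C)C | intermediate
14 | 1,7-bis(isovalerate), tris-silyl ether | CC(C)(C)[Si](C)(C)OCC1=CO[C@@H](OC(=O)CC(C)C)[C@H]2C1=C[C@H](OC(=O)CC(C)C)[C@]2(O[Si](CC)(CC)CC)CO[Si](C)(C)C(C)(C)C | intermediate
15 | triol (C8, C10, C11 free) | OCC1=CO[C@@H](OC(=O)CC(C)C)[C@H]2C1=C[C@H](OC(=O)CC(C)C)[C@]2(O)CO | intermediate
16 | target | CC(=O)OCC1=CO[C@@H](OC(=O)CC(C)C)[C@H]2C1=C[C@H](OC(=O)CC(C)C)[C@]2(O)CO | target

---

**Total step count:** 14 steps (including the side-branch step 6).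
**Longest linear sequence:** 13 steps (1→2→3→4→5→9→10→11→12→13→14→15→16, i.e. steps 1–5 and 7–14).

**Three steps most likely to fail:**

1. **Step 4 (C8 hydroxymethylation).**
   - Risk: γ-deprotonation at C9 could epimerise C9, and facial selectivity could be poor.
   - Fallback: change the approach to build C8 as a ketone. Make the 7,8-dione from 4 and add LiCH2OMOM or Me3S(O)I/NaH to C8 from the convex β face. This gives C10 β and OH α, and the C7 ketone is reduced as planned.

2. **Step 7 (Mukaiyama–Michael, followed by Saegusa in step 8).**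
   - Risk: the hindered β-carbon next to the C9 vinyl and C8 quaternary centre may give poor 1,4-selectivity or yield.
   - Fallback: install C4 by conjugate addition of (E)-2-ethoxyvinyl cuprate, giving a C5–CH=CH–OEt side chain. Then introduce C11 at C4 late, by C4 iodination of the push–pull pyran and Pd-catalysed coupling with an acetoxymethyl-trifluoroborate.

3. **Step 11 (C7 reduction facial selectivity and stability).**
   - Risk: the wrong epimer may form, and the allylic alcohol ionises easily through the dienol ether.
   - Fallback: change to a reagent-controlled (R)-Me-CBS reduction, or reduce to the epimeric alcohol and invert directly to the ester by Mitsunobu reaction with isovaleric acid.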